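Remarks on the chemistry: cembrane numbering is used for every intermediate (C1 carries C15/C17, C2–C9 come from the geranyl unit, C13 carries the acetate, C14 the lactone oxygen), and geranyl acetate is taken as the commercial form of the geraniol unit.

## Analysis of the target

The target 33 is a cembranolide: a 14-membered carbocycle (C1–C14) to which an α-methylene-γ-butyrolactone is fused through C1 and C14. It has five stereocentres, all S; three are contiguous, C13 (OAc), C14 (lactone oxygen) and C1 (C15), and their substituents lie on one face of the C12–C2 zigzag, so the C13/C14 dioxygen pattern is syn and the lactone is trans-fused. The other two, C3 and C4, belong to a trans-configured trisubstituted epoxide. Two E-trisubstituted alkenes (C7=C8 and C11=C12) complete the ring, and C11=C12 is allylic to the acetate. Four sites are sensitive: the exocyclic methylene is a Michael acceptor, the epoxide opens with acid (a free O14 could close a five-membered ether onto C3), the allylic acetate can ionise or migrate, and the lactone can translactonise onto O13. The hard points are the late handling of the lactone, the choice of one out of three trisubstituted alkenes for epoxidation, the syn C13/C14 relation next to an alkene, and closure of the large ring. The strategy rests on the lactone ring O14–C16(=O)–C15(=C17H2)–C1–C14: without the single carbonyl carbon C16 it is a homopropargylic alcohol, that is, the C14 hydroxyl and an ethynyl group (C15≡C17) on the neighbouring ring carbon C1, trans to it.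

## Retrosynthetic reasoning

The acetate of 33 goes on last. It is traced to the C13 alcohol 32 and that to the silyl ether 31. No skeletal bond is cut. The C13–O bond is allylic and should be a silyl ether, not an ester, while palladium is present; an ester on O13 next to a free O14 could also migrate.

In 31 the lactone is cut at O14–C16 and at C15–C16. Both cuts meet at C16, which leaves as carbon monoxide 30, and C17 returns from a methylene to the terminal CH of an alkyne. The precursor is the macrocyclic alkynol 29. This is the place to cut because carbonyl, ring and methylene then arrive in one operation at the end, with no enolate chemistry beside the epoxide and the allylic oxygen. The forward reaction must carbonylate O14, add the acyl carbon to the internal alkyne carbon and protonate C17.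

29 comes from 28 and 27 by freeing the alkyne and O14, and 27 from the alcohol 26. The C13 stereocentre of 26 is traced to the enone 25. Hydride addition under Felkin–Anh control by the C14 silyloxy group should give the 13,14-syn alcohol that the target needs. A direct addition of a C12 nucleophile to a C13 aldehyde would be expected to favour the anti isomer. 25 is the oxidation product of the epimeric alcohols 24, so the configuration set when the ring closes does not matter.

The ring is opened at C12–C13 (24 to 23). This is the only ring bond that joins a carbinol carbon to an sp2 carbon, so a chromium-mediated, nickel-catalysed alkenyl addition (Nozaki–Hiyama–Kishi) can form it. The geometry of C11=C12 is then fixed beforehand in an alkenyl bromide and is carried through with retention.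

The aldehyde 23 comes from the bis-silyl ether 22, and 22 is cut at C10–C11 into the diene 18 and (E)-2-bromo-1-iodoprop-1-ene 20, itself made from propyne 19. Hydroboration of the terminal vinyl group of 18 and an sp3–sp2 Suzuki–Miyaura coupling at the C–I bond of 20 are mild enough for the epoxide and the silylalkyne. That matters because this end of the chain can only be built after the epoxide is in place. 18 is reached from the C9 pivalate 15 through the alcohol 16 and the enal 17.

The epoxide of 15 is traced to the alkene 14 (Shi epoxidation, enantiomeric catalyst series). At this stage C7=C8 carries the allylic pivalate at C9 and is electron-poor, while C3=C4 has only carbon neighbours. That difference would be lost once C9 is a plain methylene, so the epoxidation is placed here. 14 is the bis-silyl ether of the diol 13.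

13 is cut at C1–C15 into the cis-epoxy alcohol 9 and ethynyltrimethylsilane 10, used as its aluminium derivative 12. The opening of a 2,3-epoxy alcohol at the distal carbon with inversion turns the two centres of a Sharpless epoxidation into C14 (oxygen) and C1 (ethynyl) in the trans-type relation that the lactone fusion needs. This Lewis-acidic step has to come before the C3–C4 epoxide exists. 9 comes from the Z-allylic alcohol 8.

8 comes from the enynol 7 by Lindlar semi-hydrogenation, and 7 is cut at C1–C2 into the allylic bromide 5 and propargyl alcohol 6. 5 is made from geranyl acetate 1 through 2, 3 and 4, so the geranyl unit supplies C2–C9 with both alkene geometries already in place.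

## Alternatives that were turned down

Alternative 1: The lactone is made first. C1–C2 and C15–C17 are cut. In the forward sense the anion of the allylic sulfone A1 adds to the butenolide A2 at C1, and the lactone enolate is trapped by formaldehyde A3. This gives the trisubstituted lactone A4, with the sulfone on C2 and a hydroxymethyl group as the future methylene.
- In its favour: the trans,trans arrangement around the lactone follows from the single stereocentre of A2 by substrate control, the step is convergent, and no pressurised gas and no late transition metal touches a sensitive macrocycle.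
- Against it: C13 is still missing and must be built from the C14 side chain by addition to an aldehyde next to the lactone oxygen, where the same anti preference works against the syn relation needed. The allylic sulfone anion can attack through either terminus. The sulfone has to be removed reductively in the presence of the lactone. Ring closure, epoxidation and dehydration to the methylene all remain to be done on a molecule that already holds the lactone.
- Comparison: on early control of C1/C14 this route is as strong as the chosen one or stronger. The chosen route offers a lactone that appears only at the end, fully formed, and a C13/C14/C1 triad set in acyclic intermediates by reagent control.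

Alternative 2: C13–C14 is cut. The open-chain epoxy dialdehyde ester A5 is coupled reductively between the C14 aldehyde and the C13 enal by samarium diiodide A6, a one-electron reductant of divalent samarium, and the C14 alkoxide closes the lactone on the ester to give the hydroxy lactone A7.
- In its favour: one step forms the macrocycle, two carbinol centres and the lactone, and the chain can come from a farnesyl-type precursor with all three alkenes already in it. On step count this is the strongest of all the options.
- Against it: C13 and C14 are set together in a macrocyclic pinacol coupling, where only ring conformation decides between syn and anti and between the two faces. The enal ketyl can also couple through its β-carbon. C1 in A5 is α to an aldehyde and can epimerise. A7 still lacks the methylene, which would have to be put in by enolate chemistry beside the epoxide and the C13 oxygen.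
- Comparison: the chosen route is longer but sets each centre by a predictable acyclic reaction and needs no lactone enolate.

Alternative 3: C5–C6 and the C3–O bond of the epoxide are cut. In the open-chain lactone A8, butyllithium A9 forms the carbanion next to the C6 sulfone. This opens the terminal C4–C5 epoxide at C5 to close the 14-membered ring, and the C4 alkoxide set free displaces the C3 mesylate with inversion to give the macrocycle A10.
- In its favour: sulfone-anion ring closures are among the most dependable ways to cembrane rings, and the epoxide is formed exactly where it is wanted without any competition from C7=C8. On those two points this route is stronger than the chosen one.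
- Against it: the base meets a lactone with acidic α-hydrogens and a mesylate that can eliminate. The sulfone on C6, allylic to C7=C8, must afterwards be removed under reducing conditions that threaten the epoxide and can move the double bond. The methylene is still to be introduced.
- Comparison: the chosen route avoids reductive removal of an auxiliary group from the finished ring and makes lactone and methylene in one step.

Key step: step 23

## Steps

Step 1
Reactants: 1 geranyl acetate
Product: 2 (2E,6E)-8-hydroxy-3,7-dimethylocta-2,6-dien-1-yl acetate
Conditions: SeO2 (cat.), t-BuOOH, salicylic acid (cat.), CH2Cl2, rt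
Reagents that add atoms: tert-butyl hydroperoxide, CC(C)(C)OO (oxygen, passed on by SeO2, O=[Se]=O)
Why: SeO2 allylic oxidation (ene reaction, then 2,3-sigmatropic shift) attacks the E-methyl group of the terminal, more electron-rich alkene, since the other alkene is deactivated by the allylic acetate; the future C9 is oxidised with the E geometry kept.

Step 2
Reactants: 2 (2E,6E)-8-hydroxy-3,7-dimethylocta-2,6-dien-1-yl acetate
Product: 3 (2E,6E)-8-acetoxy-2,6-dimethylocta-2,6-dien-1-yl pivalate
Conditions: t-BuCOCl, pyridine, DMAP (cat.), CH2Cl2, 0 °C
Reagents that add atoms: pivaloyl chloride, CC(C)(C)C(=O)Cl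
Why: Acylation of the primary allylic alcohol; the pivalate survives the copper, titanium and aluminium steps and later makes C7=C8 electron-poor for the site-selective epoxidation.

Step 3
Reactants: 3 (2E,6E)-8-acetoxy-2,6-dimethylocta-2,6-dien-1-yl pivalate
Product: 4 (2E,6E)-8-hydroxy-2,6-dimethylocta-2,6-dien-1-yl pivalate
Conditions: K2CO3 (cat.), MeOH, 0 °C
Reagents that add atoms: none
Why: Transesterification removes the unhindered acetate much faster than the tert-butyl-shielded pivalate, freeing the C2 hydroxyl only.

Step 4
Reactants: 4 (2E,6E)-8-hydroxy-2,6-dimethylocta-2,6-dien-1-yl pivalate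
Product: 5 (2E,6E)-8-bromo-2,6-dimethylocta-2,6-dien-1-yl pivalate
Conditions: CBr4, PPh3, CH2Cl2, −20 → 0 °C
Reagents that add atoms: carbon tetrabromide, BrC(Br)(Br)Br
Why: Appel reaction; the primary allylic alcohol is displaced through its alkoxyphosphonium salt under neutral conditions without allylic shift.

Step 5
Reactants: 5 (2E,6E)-8-bromo-2,6-dimethylocta-2,6-dien-1-yl pivalate; 6 propargyl alcohol
Product: 7 (2E,6E)-11-hydroxy-2,6-dimethylundeca-2,6-dien-9-yn-1-yl pivalate
Conditions: CuI (cat.), Bu4NI (cat.), K2CO3, DMF, rt
Reagents that add atoms: none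
Why: Copper-acetylide substitution of a primary allylic bromide at its unhindered terminus (SN2) forms C1–C2 and gives the skipped enyne; the free hydroxyl and the pivalate are tolerated by the weak base.

Step 6
Reactants: 7 (2E,6E)-11-hydroxy-2,6-dimethylundeca-2,6-dien-9-yn-1-yl pivalate
Product: 8 (2E,6E,9Z)-11-hydroxy-2,6-dimethylundeca-2,6,9-trien-1-yl pivalate
Conditions: H2 (1 atm), Pd/CaCO3 poisoned with Pb(OAc)2, quinoline, EtOAc, rt
Reagents that add atoms: none
Why: Lindlar semi-hydrogenation adds hydrogen syn to the alkyne only, giving the Z-allylic alcohol; the trisubstituted alkenes are not reduced on the poisoned catalyst.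

Step 7
Reactants: 8 (2E,6E,9Z)-11-hydroxy-2,6-dimethylundeca-2,6,9-trien-1-yl pivalate
Product: 9 (2E,6E)-8-[(2S,3R)-3-(hydroxymethyl)oxiran-2-yl]-2,6-dimethylocta-2,6-dien-1-yl pivalate (cis-epoxide; 1S,14R)
Conditions: Ti(Oi-Pr)4 (cat.), D-(−)-diethyl tartrate (cat.), t-BuOOH, 4 Å MS, CH2Cl2, −20 °C
Reagents that add atoms: tert-butyl hydroperoxide, CC(C)(C)OO
Why: Sharpless asymmetric epoxidation touches only the allylic alcohol alkene; with the D-tartrate the oxygen is delivered to the face that gives the (2R,3S)-2,3-epoxy alcohol (numbered from the carbinol carbon), i.e. 14R and 1S. Z-allylic alcohols react more slowly and somewhat less selectively, and any minor enantiomer becomes a separable diastereomer after step 10.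

Step 8
Reactants: 9 the cis-epoxy alcohol; 10 ethynyltrimethylsilane
Product: 13 (2E,6E,9S,10S)-10,11-dihydroxy-2,6-dimethyl-9-[(trimethylsilyl)ethynyl]undeca-2,6-dien-1-yl pivalate (1S,14S), via lithium (trimethylsilyl)acetylide 11 (not isolated), via diethyl[(trimethylsilyl)ethynyl]aluminium 12 (not isolated)
Conditions: 10, n-BuLi, toluene, 0 °C; Et2AlCl; then 9, toluene/hexane, 0 °C → rt
Reagents that add atoms: n-butyllithium, [Li]CCCC (lithium of 11); diethylaluminium chloride, CC[Al](Cl)CC (aluminium and ethyl groups of 12)
Why: Alkynylaluminium opening of a 2,3-epoxy alcohol: the aluminium alkoxide of O13 directs the alkynyl group to the distal epoxide carbon C1, which is attacked with inversion. C1 becomes S with the ethynyl group, and C14 keeps its oxygen and configuration (S by the change of priorities), which is the relation needed for the trans-fused lactone.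

Step 9
Reactants: 13 the diol
Product: 14 the 10,11-bis(triethylsilyl) ether of 13 (O13 and O14 silylated)
Conditions: Et3SiOTf, 2,6-lutidine, CH2Cl2, −78 °C
Reagents that add atoms: triethylsilyl trifluoromethanesulfonate, CC[Si](CC)(CC)OS(=O)(=O)C(F)(F)F
Why: Silylation of both hydroxyls; the primary ether can later be oxidised directly to the aldehyde, and the secondary one keeps O14 away from the epoxide until the end.

Step 10
Reactants: 14 the bis(triethylsilyl) ether
Product: 15 the (3S,4S)-epoxide of 14 (oxirane on C3–C4; C7=C8 intact)
Conditions: 1,2:4,5-di-O-isopropylidene-β-L-erythro-2,3-hexodiulo-2,6-pyranose (30 mol%), KHSO5 (as 2KHSO5·KHSO4·K2SO4), K2CO3, Bu4NHSO4, MeCN/CH2(OMe)2/aq. Na2B4O7 buffer, 0 °C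
Reagents that add atoms: potassium peroxymonosulfate, [K+].[O-]S(=O)(=O)OO (oxygen, passed on by the dioxirane of the ketone)
Why: Shi epoxidation: the chiral dioxirane attacks the more electron-rich C3=C4, because C7=C8 is deactivated by the allylic pivalate. The L-fructose-derived ketone gives the (S,S)-epoxide of an E-trisubstituted alkene through the spiro transition state, the mirror image of the (R,R) sense of the D-series, so C3 and C4 are set by the catalyst.

Step 11
Reactants: 15 the epoxy pivalate
Product: 16 the C9 allylic alcohol (pivalate removed from 15)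
Conditions: i-Bu2AlH, CH2Cl2, −78 °C
Reagents that add atoms: none
Why: Reductive cleavage of the ester at low temperature; silyl ethers, silylalkyne and the trisubstituted epoxide are not attacked at −78 °C.

Step 12
Reactants: 16 the C9 allylic alcohol
Product: 17 the (7E)-C9 enal
Conditions: MnO2, CH2Cl2, rt
Reagents that add atoms: none
Why: MnO2 oxidises allylic alcohols selectively and under neutral conditions, with the alkene geometry retained.

Step 13
Reactants: 17 the C9 enal
Product: 18 the (7E)-7,9-diene (C9=C10 terminal vinyl group)
Conditions: Ph3PCH3Br, KN(SiMe3)2, THF, −78 → 0 °C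
Reagents that add atoms: methyltriphenylphosphonium bromide, C[P+](c1ccccc1)(c1ccccc1)c1ccccc1.[Br-]
Why: Wittig methylenation adds C10; the salt-free ylide does not touch the epoxide or the silyl groups and creates no new stereo-element.

Step 14
Reactants: 19 propyne
Product: 20 (E)-2-bromo-1-iodoprop-1-ene
Conditions: IBr, CH2Cl2, −78 → 0 °C
Reagents that add atoms: iodine monobromide, BrI
Why: Anti addition of iodine monobromide through the iodonium ion puts iodine on the terminal carbon and bromide on the internal one, so iodine and bromine end up trans; this fixes the future C11=C12 geometry.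

Step 15
Reactants: 18 the diene; 20 (E)-2-bromo-1-iodoprop-1-ene
Product: 22 the (7E,11E)-12-bromo-7,11-diene with C13 and C14 triethylsilyl ethers, via B-alkyl-9-borabicyclo[3.3.1]nonane 21 (not isolated)
Conditions: 9-BBN, THF, 0 °C → rt; then 20, Pd(dppf)Cl2 (cat.), AsPh3, Cs2CO3, DMF/H2O, rt
Reagents that add atoms: 9-borabicyclo[3.3.1]nonane, B1C2CCCC1CCC2 (its boron bicycle is carried by 21 only; 22 keeps one hydrogen from it)
Why: 9-BBN adds to the terminal vinyl group of the diene at C10, far faster than to a trisubstituted alkene or a hindered silylalkyne. In the B-alkyl Suzuki–Miyaura coupling zerovalent palladium inserts into the C–I bond of 20 in preference to the C–Br bond and couples with retention, forming C10–C11 and leaving the E-alkenyl bromide.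

Step 16
Reactants: 22 the alkenyl bromide
Product: 23 the C13 aldehyde (O14 still a triethylsilyl ether)
Conditions: (COCl)2, DMSO, CH2Cl2, −78 → −40 °C; then Et3N, −78 → 0 °C
Reagents that add atoms: none
Why: Under Swern conditions a primary triethylsilyl ether is cleaved and oxidised in one operation while the more hindered secondary one stays; this saves a separate deprotection, and the α-silyloxy aldehyde is not epimerised at low temperature.

Step 17
Reactants: 23 the bromo aldehyde
Product: 24 the macrocyclic allylic alcohols (14-membered ring; both C13 epimers)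
Conditions: CrCl2, NiCl2 (cat.), DMF, 50 °C, slow addition, 2 mM
Reagents that add atoms: none
Why: Nozaki–Hiyama–Kishi macrocyclisation: zerovalent nickel inserts into the C–Br bond, the alkenyl group passes to trivalent chromium and adds to the aldehyde, forming C12–C13 with retention of the C11=C12 geometry. The epoxide, silyl ethers and silylalkyne are inert to divalent chromium; the C13 configuration is not relied on because both epimers converge in step 18.

Step 18
Reactants: 24 the macrocyclic alcohols
Product: 25 the macrocyclic C13 enone
Conditions: Dess–Martin periodinane, NaHCO3, CH2Cl2, 0 °C → rt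
Reagents that add atoms: none
Why: Buffered Dess–Martin oxidation converts both epimeric allylic alcohols into one enone without acid that would endanger the epoxide.

Step 19
Reactants: 25 the enone
Product: 26 the (13S)-allylic alcohol
Conditions: LiBH(s-Bu)3, THF, −78 °C; AcOH, −78 °C
Reagents that add atoms: none
Why: 1,2-Reduction of the β-substituted enone by a bulky, non-chelating hydride under Felkin–Anh control: the C14–OSiEt3 bond lies anti to the incoming hydride, which passes H14, and this gives the 13,14-syn alcohol, i.e. 13S. The cold acidic quench is meant to stop silyl migration from O14 to the new alkoxide.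

Step 20
Reactants: 26 the (13S)-alcohol
Product: 27 the C13 tert-butyldimethylsilyl ether
Conditions: t-BuMe2SiOTf, 2,6-lutidine, CH2Cl2, −78 → 0 °C
Reagents that add atoms: tert-butyldimethylsilyl trifluoromethanesulfonate, CC(C)(C)[Si](C)(C)OS(=O)(=O)C(F)(F)F
Why: Silyl triflate protection of the hindered allylic alcohol; O13 now carries the more robust of the two silyl groups.

Step 21
Reactants: 27 the fully silylated macrocycle
Product: 28 the terminal alkyne (C–SiMe3 cleaved)
Conditions: K2CO3 (cat.), MeOH, 0 °C → rt
Reagents that add atoms: none
Why: Methoxide cleaves the alkynyl–silicon bond only (protodesilylation); both silyl ethers are in place, so no hydroxyl is free to take part in silyl migration.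

Step 22
Reactants: 28 the terminal alkyne
Product: 29 the macrocyclic alkynol (C14 hydroxyl free, C13 silyl ether)
Conditions: HF·pyridine, pyridine, THF, 0 °C
Reagents that add atoms: none
Why: Buffered fluoride desilylation removes the triethylsilyl ether much faster than the hindered tert-butyldimethylsilyl ether; O14 is freed only now and under buffered conditions, because it lies within reach of the epoxide.

Step 23
Reactants: 29 the macrocyclic alkynol; 30 carbon monoxide
Product: 31 the 13-O-silyl α-methylene lactone
Conditions: PdCl2 (5 mol%), PPh3 (10 mol%), SnCl2 (5 mol%), CO (7 atm), MeCN, 75 °C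
Reagents that add atoms: none
Why: This is the palladium-catalysed cyclocarbonylation of homopropargylic alcohols to α-methylene-γ-butyrolactones, a reaction type established for trans-2-ethynylcycloalkanols. Under CO the C14 hydroxyl is carbonylated on divalent palladium to an alkoxycarbonyl complex, which puts the future C16 on O14. The C15≡C17 bond then inserts syn into the Pd–C(O)O bond, so that C16 bonds to the internal carbon C15 and palladium ends on C17; this closes the ring O14–C16–C15–C1–C14 in the 5-exo-dig mode. Protonolysis of the C17–Pd bond by the acid set free in the first stage gives the exocyclic methylene and returns divalent palladium, so no oxidant is needed. No stereocentre is created: C1 and C14 are already trans on the large ring, and the trans fusion of the lactone follows from that. The exo mode is secured by geometry, because a syn insertion in the endo sense would put a trans double bond into a six-membered ring. Selectivity for O14 is secured by the silyl ether on O13, which rules out a six-membered lactone and keeps the allylic C13–O bond from ionising on any zerovalent palladium. The epoxide must survive the Lewis acid, so SnCl2 is kept at catalyst level.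

Step 24
Reactants: 31 the 13-O-silyl lactone
Product: 32 the 13-hydroxy lactone
Conditions: HF·pyridine, pyridine, THF, 0 °C → rt
Reagents that add atoms: none
Why: Fluoride cleavage of the silyl ether under buffered, non-basic conditions, which spare the Michael acceptor and avoid base-induced translactonisation onto O13.

Step 25
Reactants: 32 the 13-hydroxy lactone
Product: 33 the target
Conditions: Ac2O, pyridine, DMAP (cat.), CH2Cl2, 0 °C
Reagents that add atoms: acetic anhydride, CC(=O)OC(C)=O
Why: Acylation of the only free hydroxyl with retention at C13; short reaction at 0 °C keeps the amine base away from the methylene lactone.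

## Compound list

1 | geranyl acetate, (2E)-3,7-dimethylocta-2,6-dien-1-yl acetate | CC(C)=CCC/C(C)=C/COC(C)=O | starting material
2 | (2E,6E)-8-hydroxy-3,7-dimethylocta-2,6-dien-1-yl acetate | OC/C(C)=C/CC/C(C)=C/COC(C)=O | intermediate
3 | (2E,6E)-8-acetoxy-2,6-dimethylocta-2,6-dien-1-yl pivalate | CC(C)(C)C(=O)OC/C(C)=C/CC/C(C)=C/COC(C)=O | intermediate
4 | (2E,6E)-8-hydroxy-2,6-dimethylocta-2,6-dien-1-yl pivalate | CC(C)(C)C(=O)OC/C(C)=C/CC/C(C)=C/CO | intermediate
5 | (2E,6E)-8-bromo-2,6-dimethylocta-2,6-dien-1-yl pivalate | CC(C)(C)C(=O)OC/C(C)=C/CC/C(C)=C/CBr | intermediate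
6 | propargyl alcohol (prop-2-yn-1-ol) | C#CCO | starting material
7 | (2E,6E)-11-hydroxy-2,6-dimethylundeca-2,6-dien-9-yn-1-yl pivalate | CC(C)(C)C(=O)OC/C(C)=C/CC/C(C)=C/CC#CCO | intermediate
8 | (2E,6E,9Z)-11-hydroxy-2,6-dimethylundeca-2,6,9-trien-1-yl pivalate | CC(C)(C)C(=O)OC/C(C)=C/CC/C(C)=C/C/C=C\CO | intermediate
9 | (2E,6E)-8-[(2S,3R)-3-(hydroxymethyl)oxiran-2-yl]-2,6-dimethylocta-2,6-dien-1-yl pivalate (cis-epoxy alcohol, 1S,14R) | CC(C)(C)C(=O)OC/C(C)=C/CC/C(C)=C/C[C@@H]1O[C@@H]1CO | intermediate
10 | ethynyltrimethylsilane | C#C[Si](C)(C)C | starting material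
11 | lithium (trimethylsilyl)acetylide | [Li]C#C[Si](C)(C)C | intermediate
12 | diethyl[(trimethylsilyl)ethynyl]aluminium | CC[Al](CC)C#C[Si](C)(C)C | intermediate
13 | (2E,6E,9S,10S)-10,11-dihydroxy-2,6-dimethyl-9-[(trimethylsilyl)ethynyl]undeca-2,6-dien-1-yl pivalate (1S,14S diol) | CC(C)(C)C(=O)OC/C(C)=C/CC/C(C)=C/C[C@@H](C#C[Si](C)(C)C)[C@H](O)CO | intermediate
14 | bis(triethylsilyl) ether of 13 (O13 and O14) | CC(C)(C)C(=O)OC/C(C)=C/CC/C(C)=C/C[C@@H](C#C[Si](C)(C)C)[C@H](O[Si](CC)(CC)CC)CO[Si](CC)(CC)CC | intermediate
15 | (3S,4S)-3,4-epoxide of 14, C9 pivalate (1S,3S,4S,14S; 7E) | CC(C)(C)C(=O)OC/C(C)=C/CC[C@]1(C)O[C@H]1C[C@@H](C#C[Si](C)(C)C)[C@H](O[Si](CC)(CC)CC)CO[Si](CC)(CC)CC | intermediate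
16 | C9 allylic alcohol from 15 (pivalate removed) | OC/C(C)=C/CC[C@]1(C)O[C@H]1C[C@@H](C#C[Si](C)(C)C)[C@H](O[Si](CC)(CC)CC)CO[Si](CC)(CC)CC | intermediate
17 | (7E)-C9 enal from 16 | O=C/C(C)=C/CC[C@]1(C)O[C@H]1C[C@@H](C#C[Si](C)(C)C)[C@H](O[Si](CC)(CC)CC)CO[Si](CC)(CC)CC | intermediate
18 | (7E)-7,9-diene (C9=C10 vinyl group) from 17 | C=C/C(C)=C/CC[C@]1(C)O[C@H]1C[C@@H](C#C[Si](C)(C)C)[C@H](O[Si](CC)(CC)CC)CO[Si](CC)(CC)CC | intermediate
19 | propyne | CC#C | starting material
20 | (E)-2-bromo-1-iodoprop-1-ene | C/C(Br)=C\I | intermediate
21 | B-alkyl-9-borabicyclo[3.3.1]nonane from 18 (boron on C10) | C1CC2CCCC(C1)B2CC/C(C)=C/CC[C@]1(C)O[C@H]1C[C@@H](C#C[Si](C)(C)C)[C@H](O[Si](CC)(CC)CC)CO[Si](CC)(CC)CC | intermediate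
22 | open-chain (7E,11E)-12-bromo-7,11-diene, (3S,4S)-epoxide, C1 (trimethylsilyl)ethynyl, O13 and O14 triethylsilyl ethers | C/C(Br)=C\CC/C(C)=C/CC[C@]1(C)O[C@H]1C[C@@H](C#C[Si](C)(C)C)[C@H](O[Si](CC)(CC)CC)CO[Si](CC)(CC)CC | intermediate
23 | C13 aldehyde from 22 (14S triethylsilyloxy) | C/C(Br)=C\CC/C(C)=C/CC[C@]1(C)O[C@H]1C[C@@H](C#C[Si](C)(C)C)[C@H](O[Si](CC)(CC)CC)C=O | intermediate
24 | macrocyclic allylic alcohols: 14-membered ring, (1S,3S,4S,14S), 7E,11E, 3,4-epoxide, C1 (trimethylsilyl)ethynyl, 14-triethylsilyloxy, 13-hydroxyl as both epimers | C[Si](C)(C)C#C[C@@H]1C[C@@H]2O[C@@]2(C)CC/C=C(\C)CC/C=C(\C)C(O)[C@H]1O[Si](CC)(CC)CC | intermediate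
25 | macrocyclic C13 enone from 24 | C[Si](C)(C)C#C[C@@H]1C[C@@H]2O[C@@]2(C)CC/C=C(\C)CC/C=C(\C)C(=O)[C@H]1O[Si](CC)(CC)CC | intermediate
26 | (13S)-allylic alcohol (1S,3S,4S,13S,14S), 14-triethylsilyloxy, C1 (trimethylsilyl)ethynyl | C[Si](C)(C)C#C[C@@H]1C[C@@H]2O[C@@]2(C)CC/C=C(\C)CC/C=C(\C)[C@H](O)[C@H]1O[Si](CC)(CC)CC | intermediate
27 | 13-O-tert-butyldimethylsilyl ether of 26 | C[Si](C)(C)C#C[C@@H]1C[C@@H]2O[C@@]2(C)CC/C=C(\C)CC/C=C(\C)[C@H](O[Si](C)(C)C(C)(C)C)[C@H]1O[Si](CC)(CC)CC | intermediate
28 | terminal alkyne from 27 (13-OTBS, 14-OTES, C1 ethynyl) | C#C[C@@H]1C[C@@H]2O[C@@]2(C)CC/C=C(\C)CC/C=C(\C)[C@H](O[Si](C)(C)C(C)(C)C)[C@H]1O[Si](CC)(CC)CC | intermediate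
29 | macrocyclic alkynol (1S,3S,4S,13S,14S): 14-hydroxyl, 1-ethynyl, 13-tert-butyldimethylsilyloxy, 3,4-epoxide, 7E,11E | C#C[C@@H]1C[C@@H]2O[C@@]2(C)CC/C=C(\C)CC/C=C(\C)[C@H](O[Si](C)(C)C(C)(C)C)[C@H]1O | intermediate
30 | carbon monoxide | [C-]#[O+] | starting material
31 | 13-O-tert-butyldimethylsilyl analogue of the target (complete α-methylene lactone) | C=C1C(=O)O[C@H]2[C@H]1C[C@@H]1O[C@@]1(C)CC/C=C(\C)CC/C=C(\C)[C@@H]2O[Si](C)(C)C(C)(C)C | intermediate
32 | 13-hydroxy lactone (13-deacetyl target) | C=C1C(=O)O[C@H]2[C@H]1C[C@@H]1O[C@@]1(C)CC/C=C(\C)CC/C=C(\C)[C@@H]2O | intermediate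
33 | target | C=C1C(=O)O[C@H]2[C@H]1C[C@@H]1O[C@@]1(C)CC/C=C(\C)CC/C=C(\C)[C@@H]2OC(C)=O | target

## Step count and least certain steps

Total step count: 25. Longest linear sequence: 24 steps (steps 1–13 and 15–25); step 14 is a one-step side branch.

Step 23 (key step). Most likely to go wrong: acid-promoted opening of the C3–C4 epoxide before or during carbonylation. SnCl2 and the HCl equivalent are Lewis and Brønsted acids, and the free O14 can attack C3 across the ring to give a tetrahydrofuran; chloride can also open the epoxide. The hindered secondary hydroxyl may carbonylate slowly, which lengthens the exposure.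
Fallback: a two-stage route through an iodoalkene, in which carbon monoxide is taken up under basic conditions. It sets out from 28 and comes back at 31. Ruthenium-catalysed Markovnikov hydrosilylation of the terminal alkyne ([Cp*Ru(MeCN)3]PF6, Et3SiH, CH2Cl2) should give the 1,1-disubstituted vinylsilane F1. Iododesilylation (N-iodosuccinimide, 2,6-lutidine, (CF3)2CHOH, 0 °C) gives the 2-iodoalkene F2. HF·pyridine/pyridine frees O14 to give the hydroxy iodoalkene F3. Zerovalent palladium then closes the lactone by oxidative addition into the C–I bond, CO insertion and capture by O14 (Pd(PPh3)4, CO 1 atm, K2CO3, THF, 50 °C).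

Step 17 (macrocyclisation). Most likely to go wrong: slow insertion of zerovalent nickel into the hindered, trisubstituted alkenyl bromide. That would let reduction or pinacol coupling of the aldehyde and intermolecular addition take over, even at high dilution.
Fallback: ring closure by nickel-catalysed reductive coupling of an alkyne with the aldehyde, which needs no alkenyl halide and so also bypasses steps 12–16. It sets out from 16 and comes back at 24. Appel bromination (CBr4, PPh3) gives the allylic bromide F4. Alkylation with 1,3-dilithiopropyne (from 19 and two equivalents of n-BuLi), followed by MeI on the resulting acetylide, gives the methyl alkyne F5. Swern oxidation of the primary silyl ether gives the ynal F6. Ni(cod)2 (cat.), PBu3, Et3B at high dilution should then join C12 to C13 with syn delivery of hydrogen to C11; the ligand must be chosen to favour attack at the methyl-bearing alkyne carbon.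

Step 19 (C13 configuration). Most likely to go wrong: poor facial selectivity. In the macrocycle the exposed face of the enone may be set by ring conformation and not by the C14 substituent, and the alkoxide can start silyl migration if the quench is slow.
Fallback: correct the centre by inversion instead of controlling the reduction. It sets out from 25 and comes back at 26. If the reduction gives mainly the (13R)-alcohol F7, a Mitsunobu reaction (4-nitrobenzoic acid, PPh3, diisopropyl azodicarboxylate) should give the (13S)-4-nitrobenzoate F8, and i-Bu2AlH at −78 °C cleaves the ester.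

Step 8 (epoxide opening). Most likely to go wrong: loss of regiocontrol. In a cis-epoxy alcohol the alkynyl group may attack C14 as well as C1, and the aluminium alkoxide can trigger epoxide migration.
Fallback: open the O-protected epoxide with an external nucleophile, where the inductive effect of the C13 oxygen directs attack to C1. It sets out from 9 and comes back at 13. Silylation (t-BuMe2SiCl, imidazole) gives the silyl ether F9. Lithium (trimethylsilyl)acetylide with BF3·OEt2 in THF at −78 °C gives the alkynyl alcohol F10. HF·pyridine removes the primary silyl ether; no acid-sensitive epoxide is present at that stage.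

## Further compounds

F1 | step 23 | vinylsilane from 28: C1 bears a 1-(triethylsilyl)vinyl group; 13-OTBS, 14-OTES | C=C([Si](CC)(CC)CC)[C@@H]1C[C@@H]2O[C@@]2(C)CC/C=C(\C)CC/C=C(\C)[C@H](O[Si](C)(C)C(C)(C)C)[C@H]1O[Si](CC)(CC)CC
F2 | step 23 | 2-iodoalkene: C1 bears a 1-iodovinyl group; 13-OTBS, 14-OTES | C=C(I)[C@@H]1C[C@@H]2O[C@@]2(C)CC/C=C(\C)CC/C=C(\C)[C@H](O[Si](C)(C)C(C)(C)C)[C@H]1O[Si](CC)(CC)CC
F3 | step 23 | hydroxy iodoalkene: C1 1-iodovinyl, 14-hydroxyl, 13-OTBS | C=C(I)[C@@H]1C[C@@H]2O[C@@]2(C)CC/C=C(\C)CC/C=C(\C)[C@H](O[Si](C)(C)C(C)(C)C)[C@H]1O
F4 | step 17 | C9 allylic bromide from 16 | BrC/C(C)=C/CC[C@]1(C)O[C@H]1C[C@@H](C#C[Si](C)(C)C)[C@H](O[Si](CC)(CC)CC)CO[Si](CC)(CC)CC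
F5 | step 17 | methyl alkyne (C11≡C12–CH3) with O13 and O14 triethylsilyl ethers | CC#CCC/C(C)=C/CC[C@]1(C)O[C@H]1C[C@@H](C#C[Si](C)(C)C)[C@H](O[Si](CC)(CC)CC)CO[Si](CC)(CC)CC
F6 | step 17 | ynal: C13 aldehyde of F5 | CC#CCC/C(C)=C/CC[C@]1(C)O[C@H]1C[C@@H](C#C[Si](C)(C)C)[C@H](O[Si](CC)(CC)CC)C=O
F7 | step 19 | (13R)-epimer of 26 | C[Si](C)(C)C#C[C@@H]1C[C@@H]2O[C@@]2(C)CC/C=C(\C)CC/C=C(\C)[C@@H](O)[C@H]1O[Si](CC)(CC)CC
F8 | step 19 | (13S)-4-nitrobenzoate of 26 | C[Si](C)(C)C#C[C@@H]1C[C@@H]2O[C@@]2(C)CC/C=C(\C)CC/C=C(\C)[C@H](OC(=O)c2ccc(cc2)[N+](=O)[O-])[C@H]1O[Si](CC)(CC)CC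
F9 | step 8 | tert-butyldimethylsilyl ether of 9 | CC(C)(C)C(=O)OC/C(C)=C/CC/C(C)=C/C[C@@H]1O[C@@H]1CO[Si](C)(C)C(C)(C)C
F10 | step 8 | 13-O-tert-butyldimethylsilyl ether of 13 (O14 free) | CC(C)(C)C(=O)OC/C(C)=C/CC/C(C)=C/C[C@@H](C#C[Si](C)(C)C)[C@H](O)CO[Si](C)(C)C(C)(C)C
A1 | alternative 1 | (2E,6E)-2,6-dimethyl-8-(phenylsulfonyl)octa-2,6-dien-1-yl pivalate | O=S(=O)(c1ccccc1)C/C=C(\C)CC/C=C(\C)COC(=O)C(C)(C)C
A2 | alternative 1 | (S)-5-[(tert-butyldiphenylsilyloxy)methyl]furan-2(5H)-one | O=C1C=C[C@@H](CO[Si](c2ccccc2)(c2ccccc2)C(C)(C)C)O1
A3 | alternative 1 | formaldehyde | C=O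
A4 | alternative 1 | trans,trans-trisubstituted γ-lactone with C2 phenylsulfonyl (both epimers), C17 hydroxymethyl and the C2–C9 chain | OC[C@@H]1C(=O)O[C@H](CO[Si](c2ccccc2)(c2ccccc2)C(C)(C)C)[C@H]1C(S(=O)(=O)c1ccccc1)/C=C(\C)CC/C=C(\C)COC(=O)C(C)(C)C
A5 | alternative 2 | open-chain (1S,3S,4S)-epoxy dialdehyde methyl ester (C14 aldehyde, C13 enal, C16 ester) | COC(=O)C[C@@H](C=O)C[C@@H]1O[C@@]1(C)CC/C=C(\C)CC/C=C(\C)C=O
A6 | alternative 2 | samarium diiodide | I[Sm]I
A7 | alternative 2 | macrocyclic 13-hydroxy γ-lactone without exocyclic methylene and acetyl group | C1C(=O)O[C@H]2[C@H]1C[C@@H]1O[C@@]1(C)CC/C=C(\C)CC/C=C(\C)[C@@H]2O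
A8 | alternative 3 | open-chain γ-lactone with C6 phenylsulfonyl, C4–C5 epoxide, C3 mesylate and 13-OTBS | C1C(=O)O[C@H]([C@@H](O[Si](C)(C)C(C)(C)C)/C(C)=C/CC/C(C)=C/CS(=O)(=O)c2ccccc2)[C@H]1C[C@@H](OS(C)(=O)=O)[C@]1(C)CO1
A9 | alternative 3 | butyllithium | [Li]CCCC
A10 | alternative 3 | macrocyclic epoxy lactone with C6 phenylsulfonyl (both C6 epimers) and 13-OTBS | C1C(=O)O[C@H]2[C@H]1C[C@@H]1O[C@@]1(C)CC(S(=O)(=O)c1ccccc1)/C=C(\C)CC/C=C(\C)[C@@H]2O[Si](C)(C)C(C)(C)C
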